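**Conventions and one assumption.** The oxolane is numbered O1, C2 (carrying ring A, the 4-hydroxyphenyl group), C3 and C4 (the methyl carbons), C5 (carrying ring B, the 1,2,4-trisubstituted phenol). Ring C is the 4-hydroxyphenyl end of the side chain. Assumption: the sense of induction of the iridium catalyst in step 8 is taken from the parent (E)-1,2-diarylpropene class and must be confirmed on 15; the other ligand enantiomer is used if it proves opposite.

## Analysis of the target

Target 20 is a 2,5-diaryl-3,4-dimethyloxolane whose ring B carries, ortho to its phenol, a (2R)-1-(4-hydroxyphenyl)propan-2-yl group. It has three free phenols and no other functional group. Four contiguous stereocentres sit on the oxolane, (2S,3S,4R,5R): the methyls on C3 and C4 are cis, each aryl is trans to its neighbouring methyl, and the two aryls are cis across the ring oxygen. The fifth stereocentre, the (R) benzylic methine of the side chain, is isolated from the ring and must be set independently. With identical aryl groups the core would be meso, so its absolute configuration exists only through the difference between ring A on C2 and ring B on C5. A synthesis therefore has to distinguish C2 from C5 before or while C3 and C4 are set, and this is the main difficulty. Both ring C–O bonds are 4-hydroxybenzylic: they ionise under acid, with epimerisation at C2 or C5, and can be cut by hydrogenolysis. The strategy reads C3 and C4 with their cis methyls as the fusion carbons of a thiolane whose CH2–S–CH2 bridge is the two methyls in masked form, and reads C2 and C5 as the carbonyl and acetal carbons of a 5-alkoxybutenolide, which are chemically distinct.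

## Retrosynthetic reasoning

**20 from 19.** The three O–CH2Ph bonds are cut. Benzyl ethers survive the olefination base, hydride and cold Lewis acids, and keep each arene nucleophilic and para-directing for the arylations. They are removed together in one neutral step, which must not open the dibenzylic oxolane.

**19 from 17 and 18.** The C2–ring A bond is cut. C2 is a benzylic ether carbon and so a latent oxocarbenium ion, and 18 is the simplest para-directing ring A donor. Making this bond last means the acid-labile diaryl oxolane exists for one step before deprotection. The forward reaction must place ring A para on 18 and trans to the C3 methyl.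

**17 from 16.** This is a change of oxidation level only: the lactol comes from the lactone. The carbonyl of 16 is what kept C2 distinct from C5 up to this point.

**16 from 9 and 15.** The C5–ring B bond is cut at the acetal carbon of 9. Ring B arrives with its finished side chain, so the remote stereocentre is never made on the sensitive core. Placing ring B on the acetal carbon and ring A on the carbonyl carbon is what turns the (5R) configuration of the butenolide into the correct enantiomer of the near-meso core; the reverse assignment would give the mirror-image core. The forward reaction must arylate para to the ring B oxygen and trans to the C4 methyl.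

**9 from 8.** The two methyls are reconnected through sulfur (two C–S bonds). An acyclic cis-dimethyl problem becomes a cis ring fusion, which a cycloaddition gives automatically. The forward reaction is a reductive desulfurisation that must not epimerise C3, α to the lactone carbonyl.

**8 from 5 and 6, through 7.** Both ring-carbon-to-CH2 bonds are cut in a retro-[3+2] step. This leads to the symmetric dipole 7 and the butenolide 5, whose single acetal stereocentre directs the facial approach. No regiochemical question arises because 7 is symmetric.

**5 from 3 and 4, and 3 from 1.** The acetal C–O bond is cut to give the pseudo-acid 3 and the chiral alcohol 4. The crystalline (5R) epimer of 5 is obtained by equilibration and crystallisation. Compound 3 comes from 1 by photo-oxygenation, which removes the formyl carbon.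

**15 from 14, 14 from 11 and 13, 11 from 10, 13 from 12.** The side-chain stereocentre is traced to the trisubstituted alkene 14 by asymmetric hydrogenation. The C=C bond is cut to the ketone 11 and the phosphonate 13, and these come from 10 by O-benzylation and from 12 by an Arbuzov reaction. This keeps the fragment to four steps from bought materials.

## Alternatives that were turned down

**Alternative 1: keteniminium [2+2], then oxygen insertion.**
- Disconnection: C2–C3 and C4–C5, with the ring oxygen inserted afterwards.
- Forward key step: electrophilic activation of the ring A amide A1 (2-[4-(benzyloxy)phenyl]-N,N-dimethylacetamide) gives a keteniminium ion that adds to cis-2-butene A2. Hydrolysis gives the cyclobutanone A3, (2S,3S,4R)-2-[4-(benzyloxy)phenyl]-3,4-dimethylcyclobutan-1-one. Baeyer–Villiger insertion next to the benzylic carbon would give lactone A4, (3R,4S,5S)-5-[4-(benzyloxy)phenyl]-3,4-dimethyldihydrofuran-2(3H)-one, the ring A counterpart of 16.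
- For: it is shorter than the chosen route. The cis methyls follow from the alkene geometry, ring A is in place from the start so one arylation is saved, and the aryl group can settle trans by enolisation.
- Against: A1 and A2 are both achiral, so A3 forms as a racemate unless a chiral amine auxiliary controls the approach of a small unfunctionalised alkene, for which there is little to rely on. A2 is a gas used in excess. The oxygen insertion depends on one secondary α-carbon migrating in preference to another.
- Comparison: alternative 1 is stronger on step count. The chosen route offers instead an absolute configuration taken from a single crystalline diastereomer (5) and a facial bias exerted by a substituent directly on the reacting ring.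

**Alternative 2: biomimetic double quinone-methide cyclisation.**
- Disconnection: O1–C2 and O1–C5.
- Forward key step: a high-potential quinone oxidises both 4-hydroxybenzylic CH2 groups of the dibenzylbutane A5, 2-bromo-4-[(2S,3R)-4-(4-hydroxyphenyl)-2,3-dimethylbutyl]phenol. Hydration of one quinone methide and capture of the second by the new alcohol would close the oxolane A6, (2S,3S,4R,5R)-5-(3-bromo-4-hydroxyphenyl)-2-(4-hydroxyphenyl)-3,4-dimethyloxolane.
- For: one step closes the ring and sets C2 and C5 without protecting groups. Reversible capture should favour each aryl trans to its methyl. On this point it is stronger than the chosen route, which needs two separate arylations.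
- Against: A5 is itself near-meso, so its two methyl centres pose the same absolute-configuration problem as the target core and need their own asymmetric synthesis. Double benzylic oxidation of electron-rich phenols competes with over-oxidation and oligomerisation, and the brominated ring is the less readily oxidised one. The side chain would then have to be attached at the bromide by a stereoretentive secondary-alkyl coupling late in the route.
- Comparison: the chosen route solves the C2/C5 differentiation within the key intermediate and brings the side chain in ready-made on 15.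

**Alternative 3: carbene C–H insertion through a benzyl-ether tether.**
- Disconnection: the methine–CH2 bond of the side chain.
- Forward key step: the diazoester A7, methyl 2-[2-{[4-(benzyloxy)phenyl]methoxy}-5-bromophenyl]-2-diazoacetate, loses nitrogen on a chiral dirhodium tetracarboxylate (divalent rhodium). The carbene inserts into the benzylic C–H bond of the tether and gives A8, methyl (2R,3S)-2-[4-(benzyloxy)phenyl]-5-bromo-2,3-dihydro-1-benzofuran-3-carboxylate.
- For: this class of ring closure is well established with high enantiocontrol, and the bromide fixes the point of attachment on ring B without any regiochemical question. On both points it is as strong as or stronger than step 8 and step 9 of the chosen route.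
- Against: the key step spends its asymmetric induction on the isolated side-chain centre. It builds a ring and a second stereocentre that are later destroyed. The ester must be taken down to a methyl group in several redox steps, and the benzylic C–O bond must be cleaved without losing bromine. The centre α to the ester is epimerisable. The four contiguous centres of the oxolane remain unaddressed.
- Comparison: alternative 3 could replace the fragment synthesis but not the core. The chosen strategy puts its key step on the core and makes the side-chain centre in four steps without a sacrificial ring.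

Key step: step 3

## Route

Step 1
Reactants: 1 furfural
Product: 3 5-hydroxyfuran-2(5H)-one (racemic), via furfural endoperoxide 2 (not isolated)
Conditions: O2, hν (visible), rose bengal (C20H2Cl4I4Na2O5, cat.), MeOH, 20 °C
Reagents that add atoms: dioxygen, O=O
Why: Dye-sensitised photo-oxygenation of a furan: singlet oxygen adds [4+2] to give 2, methanol attacks the formyl group, and fragmentation with loss of methyl formate leaves the γ-hydroxybutenolide.

Step 2
Reactants: 3 5-hydroxyfuran-2(5H)-one; 4 (−)-menthol
Product: 5 (5R)-5-{[(1R,2S,5R)-2-isopropyl-5-methylcyclohexyl]oxy}furan-2(5H)-one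
Conditions: cat. camphorsulfonic acid, toluene, reflux (Dean–Stark); crystallisation from hexane, mother liquor re-equilibrated with acid
Reagents that add atoms: none
Why: Acid-catalysed acetalisation of the pseudo-acid gives both C5 epimers, which interconvert under the same acid; the (5R) epimer is the crystalline one, so equilibration and crystallisation should deliver a single diastereomer whose acetal carbon is the source of absolute configuration for the core.

Step 3
Reactants: 5 (5R)-5-(menthyloxy)furan-2(5H)-one; 6 chloromethyl trimethylsilylmethyl sulfide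
Product: 8 (3R,3aR,6aS)-3-{[(1R,2S,5R)-2-isopropyl-5-methylcyclohexyl]oxy}tetrahydro-1H,3H-thieno[3,4-c]furan-1-one, via thioformaldehyde S-methylide 7 (not isolated)
Conditions: CsF (4 equiv), 6 (2.5 equiv, slow addition), MeCN, 20 °C
Reagents that add atoms: none
Why: Fluoride attacks silicon of 6, and 1,3-elimination of fluorotrimethylsilane and chloride releases the parent thiocarbonyl ylide 7, a sulfur-centred 4π 1,3-dipole. Compound 7 adds to the electron-poor C3=C4 bond of 5 in a concerted [3+2] cycloaddition controlled by the dipole HOMO and the alkene LUMO, forming both ring-carbon-to-CH2 bonds at once. The closest known reaction types are the cycloaddition of this ylide to butenolides, enones and maleimides, and the anti-selective 1,3-dipolar cycloadditions of 5-menthyloxyfuranone. The thiolane ring is closed intermolecularly by this two-bond cycloaddition with no separate cyclisation, and because the addition is suprafacial on the alkene the new ring can only be cis-fused to the lactone. The cis relation of the new stereocentres C3a and C6a therefore follows from concertedness. Their absolute configuration is controlled by the (5R) acetal carbon next to the reacting C4: its menthyloxy group shields one face of the nearly planar butenolide, so 7 approaches anti to it. The step needs π-facial selectivity and needs 7 to be trapped faster than it self-condenses; the first is secured by the C5 substituent and the second by generating 7 slowly in the presence of 5, with 6 in excess. Any syn adduct is a diastereomer of 8 because of the menthyl group and can be removed by crystallisation or chromatography.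

Step 4
Reactants: 8 cis-fused thiolane lactone acetal
Product: 9 (3S,4R,5R)-3,4-dimethyl-5-{[(1R,2S,5R)-2-isopropyl-5-methylcyclohexyl]oxy}dihydrofuran-2(3H)-one
Conditions: Raney Ni (W-2 grade, washed to neutrality; zerovalent nickel), EtOH, 20 → 50 °C
Reagents that add atoms: none
Why: Reductive desulfurisation cleaves both C–S bonds on the nickel surface and replaces them by C–H, so the two ring CH2 groups become the C3 and C4 methyls without any stereocentre being touched; neutral nickel is used so that C3, α to the carbonyl, is not epimerised.

Step 5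
Reactants: 10 2'-hydroxyacetophenone
Product: 11 1-[2-(benzyloxy)phenyl]ethan-1-one
Conditions: BnBr, K2CO3, DMF, 60 °C
Reagents that add atoms: benzyl bromide, BrCc1ccccc1
Why: Williamson O-alkylation of the phenoxide; warming overcomes the intramolecular hydrogen bond to the ketone.

Step 6
Reactants: 12 1-(benzyloxy)-4-(chloromethyl)benzene
Product: 13 diethyl [4-(benzyloxy)benzyl]phosphonate
Conditions: P(OEt)3 (neat), 150 °C, EtCl distilled off
Reagents that add atoms: triethyl phosphite, CCOP(OCC)OCC
Why: Michaelis–Arbuzov reaction of a reactive benzylic chloride; the phosphonium intermediate is dealkylated by chloride.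

Step 7
Reactants: 11 1-[2-(benzyloxy)phenyl]ethan-1-one; 13 diethyl [4-(benzyloxy)benzyl]phosphonate
Product: 14 (E)-1-(benzyloxy)-2-{1-[4-(benzyloxy)phenyl]prop-1-en-2-yl}benzene
Conditions: NaH, DME, 0 → 85 °C; (E) isomer by crystallisation
Reagents that add atoms: none
Why: Horner–Wadsworth–Emmons olefination of an aryl methyl ketone with a benzylphosphonate anion; the (E) alkene, with the two aryl groups trans, is the favoured product and is purified because step 8 needs a geometrically pure alkene.

Step 8
Reactants: 14 (E)-alkene
Product: 15 1-(benzyloxy)-2-{(2R)-1-[4-(benzyloxy)phenyl]propan-2-yl}benzene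
Conditions: H2 (50 bar), [Ir(C8H12)(L)][B(C6H3(CF3)2)4] (1 mol %; L = (S)-4-tert-butyl-2-[2-(diphenylphosphanyl)phenyl]-4,5-dihydrooxazole; monovalent iridium), CH2Cl2, 25 °C
Reagents that add atoms: none
Why: Iridium–phosphinooxazoline catalysts hydrogenate unfunctionalised (E)-1,2-diarylpropenes, their standard substrate class, by face-selective coordination of the alkene in the chiral N,P pocket; this sets the side-chain (R) centre, and the benzyl ethers are inert to the homogeneous catalyst.

Step 9
Reactants: 9 dimethyl lactone acetal; 15 (R)-side-chain arene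
Product: 16 (3S,4R,5R)-5-[4-(benzyloxy)-3-{(2R)-1-[4-(benzyloxy)phenyl]propan-2-yl}phenyl]-3,4-dimethyldihydrofuran-2(3H)-one
Conditions: SnCl4 (1.5 equiv), 9 (1.2 equiv), CH2Cl2, −78 → −20 °C
Reagents that add atoms: none
Why: Friedel–Crafts alkylation by a lactone acetal (pseudoester): SnCl4 ionises the acetal carbon, either by loss of the menthyloxy group or by opening to the alkoxycarbenium carboxylate, and both paths end in the 5-aryl lactone. The arene reacts para to the ring B benzyloxy group, its only free para position; the aryl ends up trans to the C4 methyl because the cation is attacked anti to the two cis methyls and because the benzylic C5–O bond can re-close to the more stable trans lactone.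

Step 10
Reactants: 16 5-aryl lactone
Product: 17 (3S,4R,5R)-5-[4-(benzyloxy)-3-{(2R)-1-[4-(benzyloxy)phenyl]propan-2-yl}phenyl]-3,4-dimethyloxolan-2-ol (mixture of anomers)
Conditions: iBu2AlH (1.2 equiv), CH2Cl2, −78 °C; aq. KNaC4H4O6 work-up
Reagents that add atoms: none
Why: Partial reduction of a lactone stops at the tetrahedral aluminium hemiacetal at −78 °C and gives the lactol on work-up; benzyl ethers and stereocentres are untouched, and the anomeric mixture does not matter because C2 is ionised next.

Step 11
Reactants: 17 lactol; 18 benzyl phenyl ether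
Product: 19 (2S,3S,4R,5R)-2-[4-(benzyloxy)phenyl]-5-[4-(benzyloxy)-3-{(2R)-1-[4-(benzyloxy)phenyl]propan-2-yl}phenyl]-3,4-dimethyloxolane
Conditions: 18 (5 equiv), BF3·OEt2 (2 equiv), CH2Cl2, −78 → −20 °C
Reagents that add atoms: none
Why: Friedel–Crafts arylation of a lactol: BF3·OEt2 generates the cyclic oxocarbenium ion at C2, which alkylates the para position of 18. Attack anti to the adjacent C3 methyl gives the 2,3-trans product, which should also be the thermodynamic arrangement if the benzylic ether re-ionises; excess 18 outcompetes the less reactive ortho positions of rings B and C.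

Step 12
Reactants: 19 tris(benzyl ether)
Product: 20 (2S,3S,4R,5R)-2-(4-hydroxyphenyl)-5-{4-hydroxy-3-[(2R)-1-(4-hydroxyphenyl)propan-2-yl]phenyl}-3,4-dimethyloxolane (CNP0232576.1)
Conditions: H2 (1 atm), 10 % Pd/C (palladium metal on carbon), EtOAc/MeOH, 20 °C
Reagents that add atoms: none
Why: Hydrogenolysis of aryl benzyl ethers under neutral conditions; the ArO–CH2Ph bonds should cleave faster than the two cyclic dibenzylic C–O bonds, so the reaction is stopped after three equivalents of hydrogen and the target is released without acid or base.

## Compound list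

1 | furfural (furan-2-carbaldehyde) | O=Cc1ccco1 | starting material
2 | furfural endoperoxide (2,3,7-trioxabicyclo[2.2.1]hept-5-ene-1-carbaldehyde) | O=CC12OOC(C=C1)O2 | intermediate (not isolated)
3 | 5-hydroxyfuran-2(5H)-one (racemic) | O=C1C=CC(O)O1 | intermediate
4 | (−)-menthol, (1R,2S,5R)-2-isopropyl-5-methylcyclohexan-1-ol | CC(C)[C@@H]1CC[C@@H](C)C[C@H]1O | starting material
5 | (5R)-5-{[(1R,2S,5R)-2-isopropyl-5-methylcyclohexyl]oxy}furan-2(5H)-one | O=C1C=C[C@H](O[C@@H]2C[C@H](C)CC[C@H]2C(C)C)O1 | intermediate
6 | chloromethyl trimethylsilylmethyl sulfide | C[Si](C)(C)CSCCl | starting material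
7 | thioformaldehyde S-methylide | C=[S+][CH2-] | intermediate (not isolated)
8 | (3R,3aR,6aS)-3-{[(1R,2S,5R)-2-isopropyl-5-methylcyclohexyl]oxy}tetrahydro-1H,3H-thieno[3,4-c]furan-1-one (cis-fused, menthyloxy anti to the thiolane) | S1C[C@@H]2[C@H](C1)C(=O)O[C@H]2O[C@@H]3C[C@H](C)CC[C@H]3C(C)C | intermediate
9 | (3S,4R,5R)-3,4-dimethyl-5-{[(1R,2S,5R)-2-isopropyl-5-methylcyclohexyl]oxy}dihydrofuran-2(3H)-one | C[C@@H]1[C@H](C)C(=O)O[C@H]1O[C@@H]2C[C@H](C)CC[C@H]2C(C)C | intermediate
10 | 2'-hydroxyacetophenone | CC(=O)c1ccccc1O | starting material
11 | 1-[2-(benzyloxy)phenyl]ethan-1-one | CC(=O)c1ccccc1OCc1ccccc1 | intermediate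
12 | 1-(benzyloxy)-4-(chloromethyl)benzene | ClCc1ccc(OCc2ccccc2)cc1 | starting material
13 | diethyl [4-(benzyloxy)benzyl]phosphonate | CCOP(=O)(OCC)Cc1ccc(OCc2ccccc2)cc1 | intermediate
14 | (E)-1-(benzyloxy)-2-{1-[4-(benzyloxy)phenyl]prop-1-en-2-yl}benzene | C/C(=C\c1ccc(OCc2ccccc2)cc1)c1ccccc1OCc1ccccc1 | intermediate
15 | 1-(benzyloxy)-2-{(2R)-1-[4-(benzyloxy)phenyl]propan-2-yl}benzene | C[C@H](Cc1ccc(OCc2ccccc2)cc1)c1ccccc1OCc1ccccc1 | intermediate
16 | (3S,4R,5R)-5-[4-(benzyloxy)-3-{(2R)-1-[4-(benzyloxy)phenyl]propan-2-yl}phenyl]-3,4-dimethyldihydrofuran-2(3H)-one | C[C@@H]1[C@H](C)C(=O)O[C@H]1c1ccc(OCc2ccccc2)c([C@H](C)Cc2ccc(OCc3ccccc3)cc2)c1 | intermediate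
17 | (3S,4R,5R)-5-[4-(benzyloxy)-3-{(2R)-1-[4-(benzyloxy)phenyl]propan-2-yl}phenyl]-3,4-dimethyloxolan-2-ol (anomers) | C[C@@H]1[C@H](C)C(O)O[C@H]1c1ccc(OCc2ccccc2)c([C@H](C)Cc2ccc(OCc3ccccc3)cc2)c1 | intermediate
18 | benzyl phenyl ether | c1ccccc1OCc1ccccc1 | starting material
19 | (2S,3S,4R,5R)-2-[4-(benzyloxy)phenyl]-5-[4-(benzyloxy)-3-{(2R)-1-[4-(benzyloxy)phenyl]propan-2-yl}phenyl]-3,4-dimethyloxolane | C[C@@H]1[C@H](C)[C@@H](c2ccc(OCc3ccccc3)cc2)O[C@H]1c1ccc(OCc2ccccc2)c([C@H](C)Cc2ccc(OCc3ccccc3)cc2)c1 | intermediate
20 | (2S,3S,4R,5R)-2-(4-hydroxyphenyl)-5-{4-hydroxy-3-[(2R)-1-(4-hydroxyphenyl)propan-2-yl]phenyl}-3,4-dimethyloxolane | C[C@@H]1[C@H](C)[C@@H](c2ccc(O)cc2)O[C@H]1c1ccc(O)c([C@H](C)Cc2ccc(O)cc2)c1 | target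

## Step count and least certain steps

Total: 12 steps. Longest linear sequence: 8 steps (1, 2, 3, 4, 9, 10, 11, 12). The fragment branch (steps 5 to 8) joins at step 9.

**Step 3 (key step).** The ylide may self-condense faster than it is trapped, so conversion of 5 could stall. Fluoride is mildly basic and could epimerise the acetal carbon of 5 through its furanolate before cycloaddition; together with incomplete anti facial selectivity, this would lower the stereochemical purity of the core.
Fallback, setting out from 4 and rejoining at 16: commercial 2,3-dimethylmaleic anhydride is reduced at one carbonyl (LiAlH(OtBu)3, THF, −20 °C) to 5-hydroxy-3,4-dimethylfuran-2(5H)-one F1. Acetalisation with 4 (cat. camphorsulfonic acid, toluene, reflux) and separation of the epimers gives (5S)-3,4-dimethyl-5-(menthyloxy)furan-2(5H)-one F2; the (5R) epimer is re-equilibrated with acid. Hydrogenation of F2 (H2, 50 bar, Rh/Al2O3, rhodium metal on Al2O3, EtOAc) should deliver both hydrogens anti to the menthyloxy group and give (3S,4R,5S)-3,4-dimethyl-5-(menthyloxy)dihydrofuran-2(3H)-one F3, the C5 epimer of 9. Because C5 is ionised in step 9, F3 is used there in place of 9 and gives 16.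

**Step 9.** Ionising the acyl acetal needs a Lewis acid strong enough that benzyl ethers may start to cleave or migrate. Attack may also occur at ortho positions of rings B and C. The benzylic lactone C–O bond of the product may re-ionise and take up a second arene, and loss of the C4 proton from the cation would epimerise C4.
Fallback, setting out from 9 and 15 and rejoining at 16: 9 is hydrolysed (aqueous HCl, AcOH, 50 °C) to the pseudo-acid (3S,4R)-5-hydroxy-3,4-dimethyldihydrofuran-2(3H)-one F4, which is in equilibrium with its open aldehyde acid. Compound 15 is brominated para to the ring B oxygen (N-bromosuccinimide, MeCN, 0 °C) to 1-(benzyloxy)-4-bromo-2-{(2R)-1-[4-(benzyloxy)phenyl]propan-2-yl}benzene F5. F5 is converted with Mg in THF into the arylmagnesium bromide F6 (not isolated). Two equivalents of F6 are added to F4 at −78 °C, the first acting as base, to give (2S,3R)-4-aryl-4-hydroxy-2,3-dimethylbutanoic acid F7 as a mixture at the carbinol carbon. Acid (TsOH, toluene, 60 °C) lactonises F7 and equilibrates the benzylic carbon to the trans lactone 16. Here the regiochemistry on ring B is fixed by the bromide.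

**Step 11.** The oxocarbenium ion may be captured by ortho positions of 18 or by the activated rings of another molecule of 17 (oligomerisation). Proton loss to the cyclic enol ether would epimerise C3, and reversible ionisation at C5 could scramble that centre if the temperature rises.
Fallback, setting out from 16 and rejoining at 19: commercial 4-(benzyloxy)phenylmagnesium bromide is added to 16 (THF, −78 °C) to give the hemiketal (3S,4R,5R)-2-[4-(benzyloxy)phenyl]-5-aryl-3,4-dimethyloxolan-2-ol F8. Reduction with Et3SiH and BF3·OEt2 (CH2Cl2, −78 °C) should deliver hydride anti to the C3 methyl and give mainly the C2 epimer, (2R,3S,4R,5R)-2-[4-(benzyloxy)phenyl]-5-aryl-3,4-dimethyloxolane F9. Holding F9 with BF3·OEt2 at −20 to 0 °C should equilibrate C2 through the 4-alkoxybenzylic cation to 19. Ring A is then attached through its ipso carbon, with no regiochemical question.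

**Step 8.** The ortho-benzyloxy group twists ring B out of the alkene plane, which may slow the hydrogenation and lower its enantioselectivity compared with the parent substrate. The sense of induction is unproven for this alkene, and residual (Z) isomer would give the other enantiomer.
Fallback, setting out from 11 and rejoining at 15: a Willgerodt–Kindler reaction (S8, morpholine, 130 °C) gives the thiomorpholide 2-[2-(benzyloxy)phenyl]-1-(morpholin-4-yl)ethane-1-thione F10, and hydrolysis (KOH, aqueous EtOH, reflux) gives 2-[2-(benzyloxy)phenyl]acetic acid F11. F11 is acylated onto (S)-4-benzyl-1,3-oxazolidin-2-one (pivaloyl chloride, Et3N, LiCl, THF) to give the imide (4S)-4-benzyl-3-{2-[2-(benzyloxy)phenyl]acetyl}-1,3-oxazolidin-2-one F12. Evans alkylation (NaN(SiMe3)2, MeI, THF, −78 °C) on the face away from the auxiliary benzyl group gives (4S)-4-benzyl-3-{(2S)-2-[2-(benzyloxy)phenyl]propanoyl}-1,3-oxazolidin-2-one F13. Reduction (LiBH4, THF, H2O, 0 °C) gives (2S)-2-[2-(benzyloxy)phenyl]propan-1-ol F14, and tosylation (TsCl, pyridine) gives (2S)-2-[2-(benzyloxy)phenyl]propyl 4-methylbenzenesulfonate F15. Copper-catalysed coupling of F15 with commercial 4-(benzyloxy)phenylmagnesium bromide (cat. Li2CuCl4, THF, −20 → 20 °C) gives 15; the descriptor changes from S to R only because the substituent priorities change.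

**Step 12.** Hydrogenolysis may not stop at the three aryl benzyl ethers and could cut one of the benzylic C–O bonds of the oxolane, which would open the ring.
Fallback, setting out from 15 and rejoining at 20: the benzyl ethers are exchanged for silyl ethers before the sensitive ring exists. Hydrogenolysis of 15 (H2, Pd/C, palladium metal on carbon, EtOAc) gives 2-[(2R)-1-(4-hydroxyphenyl)propan-2-yl]phenol F16. Silylation (tert-butyldimethylsilyl chloride, imidazole, DMF) gives the bis(silyl ether) F17. F17 is carried through the conditions of step 9 (with 9) to the lactone F18, of step 10 to the lactol F19, and of step 11 (with tert-butyldimethyl(phenoxy)silane in place of 18) to the tris(silyl ether) F20. Bu4NF buffered with AcOH (THF, 0 °C) then releases 20 without any reductive step.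

## Further compounds

F1 | step 3 | 5-hydroxy-3,4-dimethylfuran-2(5H)-one | CC1=C(C)C(O)OC1=O
F2 | step 3 | (5S)-3,4-dimethyl-5-{[(1R,2S,5R)-2-isopropyl-5-methylcyclohexyl]oxy}furan-2(5H)-one | CC1=C(C)[C@@H](O[C@@H]2C[C@H](C)CC[C@H]2C(C)C)OC1=O
F3 | step 3 | (3S,4R,5S)-3,4-dimethyl-5-{[(1R,2S,5R)-2-isopropyl-5-methylcyclohexyl]oxy}dihydrofuran-2(3H)-one | C[C@@H]1[C@H](C)C(=O)O[C@@H]1O[C@@H]2C[C@H](C)CC[C@H]2C(C)C
F4 | step 9 | (3S,4R)-5-hydroxy-3,4-dimethyldihydrofuran-2(3H)-one | C[C@@H]1[C@H](C)C(=O)OC1O
F5 | step 9 | 1-(benzyloxy)-4-bromo-2-{(2R)-1-[4-(benzyloxy)phenyl]propan-2-yl}benzene | C[C@H](Cc1ccc(OCc2ccccc2)cc1)c1cc(Br)ccc1OCc1ccccc1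
F6 | step 9 | [4-(benzyloxy)-3-{(2R)-1-[4-(benzyloxy)phenyl]propan-2-yl}phenyl]magnesium bromide | C[C@H](Cc1ccc(OCc2ccccc2)cc1)c1cc([Mg]Br)ccc1OCc1ccccc1
F7 | step 9 | (2S,3R)-4-[4-(benzyloxy)-3-{(2R)-1-[4-(benzyloxy)phenyl]propan-2-yl}phenyl]-4-hydroxy-2,3-dimethylbutanoic acid (C4 epimers) | C[C@@H](C(O)c1ccc(OCc2ccccc2)c([C@H](C)Cc2ccc(OCc3ccccc3)cc2)c1)[C@H](C)C(=O)O
F8 | step 11 | (3S,4R,5R)-2-[4-(benzyloxy)phenyl]-5-[4-(benzyloxy)-3-{(2R)-1-[4-(benzyloxy)phenyl]propan-2-yl}phenyl]-3,4-dimethyloxolan-2-ol | C[C@@H]1[C@H](C)C(O)(c2ccc(OCc3ccccc3)cc2)O[C@H]1c1ccc(OCc2ccccc2)c([C@H](C)Cc2ccc(OCc3ccccc3)cc2)c1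
F9 | step 11 | (2R,3S,4R,5R)-2-[4-(benzyloxy)phenyl]-5-[4-(benzyloxy)-3-{(2R)-1-[4-(benzyloxy)phenyl]propan-2-yl}phenyl]-3,4-dimethyloxolane | C[C@@H]1[C@H](C)[C@H](c2ccc(OCc3ccccc3)cc2)O[C@H]1c1ccc(OCc2ccccc2)c([C@H](C)Cc2ccc(OCc3ccccc3)cc2)c1
F10 | step 8 | 2-[2-(benzyloxy)phenyl]-1-(morpholin-4-yl)ethane-1-thione | S=C(Cc1ccccc1OCc1ccccc1)N1CCOCC1
F11 | step 8 | 2-[2-(benzyloxy)phenyl]acetic acid | OC(=O)Cc1ccccc1OCc1ccccc1
F12 | step 8 | (4S)-4-benzyl-3-{2-[2-(benzyloxy)phenyl]acetyl}-1,3-oxazolidin-2-one | O=C1OC[C@H](Cc2ccccc2)N1C(=O)Cc1ccccc1OCc1ccccc1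
F13 | step 8 | (4S)-4-benzyl-3-{(2S)-2-[2-(benzyloxy)phenyl]propanoyl}-1,3-oxazolidin-2-one | O=C1OC[C@H](Cc2ccccc2)N1C(=O)[C@@H](C)c1ccccc1OCc1ccccc1
F14 | step 8 | (2S)-2-[2-(benzyloxy)phenyl]propan-1-ol | C[C@H](CO)c1ccccc1OCc1ccccc1
F15 | step 8 | (2S)-2-[2-(benzyloxy)phenyl]propyl 4-methylbenzenesulfonate | C[C@H](COS(=O)(=O)c1ccc(C)cc1)c1ccccc1OCc1ccccc1
F16 | step 12 | 2-[(2R)-1-(4-hydroxyphenyl)propan-2-yl]phenol | C[C@H](Cc1ccc(O)cc1)c1ccccc1O
F17 | step 12 | tert-butyl{2-[(2R)-1-(4-{[tert-butyl(dimethyl)silyl]oxy}phenyl)propan-2-yl]phenoxy}dimethylsilane | C[C@H](Cc1ccc(O[Si](C)(C)C(C)(C)C)cc1)c1ccccc1O[Si](C)(C)C(C)(C)C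
F18 | step 12 | (3S,4R,5R)-5-[4-(silyloxy)-3-{(2R)-1-[4-(silyloxy)phenyl]propan-2-yl}phenyl]-3,4-dimethyldihydrofuran-2(3H)-one (silyl = tert-butyldimethylsilyl) | C[C@@H]1[C@H](C)C(=O)O[C@H]1c1ccc(O[Si](C)(C)C(C)(C)C)c([C@H](C)Cc2ccc(O[Si](C)(C)C(C)(C)C)cc2)c1
F19 | step 12 | (3S,4R,5R)-5-[4-(silyloxy)-3-{(2R)-1-[4-(silyloxy)phenyl]propan-2-yl}phenyl]-3,4-dimethyloxolan-2-ol (silyl = tert-butyldimethylsilyl; anomers) | C[C@@H]1[C@H](C)C(O)O[C@H]1c1ccc(O[Si](C)(C)C(C)(C)C)c([C@H](C)Cc2ccc(O[Si](C)(C)C(C)(C)C)cc2)c1
F20 | step 12 | (2S,3S,4R,5R)-2-[4-(silyloxy)phenyl]-5-[4-(silyloxy)-3-{(2R)-1-[4-(silyloxy)phenyl]propan-2-yl}phenyl]-3,4-dimethyloxolane (silyl = tert-butyldimethylsilyl) | C[C@@H]1[C@H](C)[C@@H](c2ccc(O[Si](C)(C)C(C)(C)C)cc2)O[C@H]1c1ccc(O[Si](C)(C)C(C)(C)C)c([C@H](C)Cc2ccc(O[Si](C)(C)C(C)(C)C)cc2)c1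
A1 | alternative 1 | 2-[4-(benzyloxy)phenyl]-N,N-dimethylacetamide | CN(C)C(=O)Cc1ccc(OCc2ccccc2)cc1
A2 | alternative 1 | cis-2-butene | C/C=C\C
A3 | alternative 1 | (2S,3S,4R)-2-[4-(benzyloxy)phenyl]-3,4-dimethylcyclobutan-1-one | C[C@@H]1[C@H](C)[C@@H](c2ccc(OCc3ccccc3)cc2)C1=O
A4 | alternative 1 | (3R,4S,5S)-5-[4-(benzyloxy)phenyl]-3,4-dimethyldihydrofuran-2(3H)-one | C[C@@H]1[C@H](C)[C@@H](c2ccc(OCc3ccccc3)cc2)OC1=O
A5 | alternative 2 | 2-bromo-4-[(2S,3R)-4-(4-hydroxyphenyl)-2,3-dimethylbutyl]phenol | C[C@@H](Cc1ccc(O)c(Br)c1)[C@H](C)Cc1ccc(O)cc1
A6 | alternative 2 | (2S,3S,4R,5R)-5-(3-bromo-4-hydroxyphenyl)-2-(4-hydroxyphenyl)-3,4-dimethyloxolane | C[C@@H]1[C@H](C)[C@@H](c2ccc(O)cc2)O[C@H]1c1ccc(O)c(Br)c1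
A7 | alternative 3 | methyl 2-[2-{[4-(benzyloxy)phenyl]methoxy}-5-bromophenyl]-2-diazoacetate | COC(=O)C(=[N+]=[N-])c1cc(Br)ccc1OCc1ccc(OCc2ccccc2)cc1
A8 | alternative 3 | methyl (2R,3S)-2-[4-(benzyloxy)phenyl]-5-bromo-2,3-dihydro-1-benzofuran-3-carboxylate | O1c2ccc(Br)cc2[C@H](C(=O)OC)[C@@H]1c1ccc(OCc2ccccc2)cc1
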